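**Retrosynthetic overview**

1. Xanthanolide numbering is used: ring A is the lactone O–C8–C7–C11–C12, ring B is C1/C5–C10, ring C is C1–C2–C3–C11'–C13'–C5, ring D is the spiro lactone and ring E is the primed cycloheptene. Rings A/B and D/E have opposite absolute configuration, so both are derived from one ketolactone made with the two antipodes of an organocatalyst (9 and its enantiomer 20).
2. Ring C is made last and stepwise, because a Diels–Alder union would add to the other face of the ring D methylene lactone. It is cut at C11'–C13' (allylic alkylation of a ring D β-keto lactone by a Morita–Baylis–Hillman carbonate on ring B) and at C1–C2 (aldol). C5–H then comes from an OH-directed hydrogenation and the C3 acetyl from enol triflate/Stille coupling.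
3. Rings B and A arise together from a cyclohexene: dibromocarbene adduct 6 opens under silver assistance with one-carbon ring expansion, and the acetate arm on C7 closes the lactone onto C8.
4. Enabling feature: in ring B the O-bearing C8, the methylene C9 and the methyl-bearing C10 are contiguous. They are the three carbons of the allyl cation of a ring-fused gem-dibromocyclopropane (C9 is the carbene carbon). The carboxyl carbon C12 sits on C7 next to C8, so its oxygen can reach only C8 and only on the same face (cis-fused ring A).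
5. Order of ring formation: six-membered carbocycle, then B + A in one step (E + D likewise), then C.

Key step: step 4

Remark: the target is taken as drawn, (1S,5R,7R,8R,10S,7'S,8'S,10'R,11'S); the sense of induction in steps 1 and 10 follows the usual enamine shielding model, and if it were opposite the two catalyst antipodes would be exchanged.

**Route**

Step 1
Reactants: 1 tert-butyl 4-oxobutanoate; 2 pent-1-en-3-one
Product: 4 tert-butyl 2-[(1R)-3-methyl-4-oxocyclohex-2-en-1-yl]acetate, via keto aldehyde 3 (not isolated)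
Conditions: (R)-2-[methoxy(diphenyl)methyl]pyrrolidine (5 mol %), ethyl 3,4-dihydroxybenzoate (20 mol %), neat, 4 °C; then LiOH (0.2 equiv), iPrOH, rt
Reagents that add atoms: none
Why: Enamine-catalysed Michael addition of the aldehyde to the vinyl ketone (the diarylmethyl group shields one enamine face and should set C7 as R), then intramolecular aldol condensation of the 1,5-keto aldehyde (Robinson-type annulation), should give the 4-substituted 2-methylcyclohexenone.

Step 2
Reactants: 4 tert-butyl 2-[(1R)-3-methyl-4-oxocyclohex-2-en-1-yl]acetate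
Product: 5 tert-butyl 2-[(8R)-6-methyl-1,4-dioxaspiro[4.5]dec-6-en-8-yl]acetate
Conditions: Me3SiOCH2CH2OSiMe3, Me3SiOTf (2 mol %), CH2Cl2, −78 °C
Reagents that add atoms: 1,2-bis(trimethylsilyloxy)ethane, C[Si](C)(C)OCCO[Si](C)(C)C
Why: Silyl-triflate-catalysed ketalization at low temperature should protect the enone carbonyl without moving the double bond and makes the alkene electron-rich enough for carbene addition.

Step 3
Reactants: 5 tert-butyl 2-[(8R)-6-methyl-1,4-dioxaspiro[4.5]dec-6-en-8-yl]acetate
Product: 6 dibromocyclopropane (CBr2 bridging C8 and C10)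
Conditions: CHBr3, KOtBu, pentane, 0 °C
Reagents that add atoms: bromoform, BrC(Br)Br
Why: Dibromocarbene (α-elimination of bromoform) should add to the only alkene, a trisubstituted one; addition anti to the acetate arm is expected, but the cyclopropane configuration is erased in step 4.

Step 4
Reactants: 6 dibromocyclopropane (CBr2 bridging C8 and C10)
Product: 7 cis-fused bromo lactone ketal (rings A and B)
Conditions: AgBF4 (1.5 equiv), 2,6-di-tert-butyl-4-methylpyridine, CH2Cl2, 0 °C to rt
Reagents that add atoms: none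
Why: Silver ion removes the endo bromide while the C8–C10 σ bond opens in a disrotatory two-electron electrocyclic process to the 2-bromocyclohept-2-enyl cation C8–C9(Br)–C10; the ester carbonyl oxygen of the C7 arm captures C8 and the tert-butyl group leaves as 2-methylpropene. The closest known reaction type is the silver-promoted electrocyclic opening of ring-fused gem-dibromocyclopropanes with capture of the allyl cation by a tethered oxygen nucleophile. Ring B closes by ring expansion (the six-membered ring gains C9 when the C8–C10 bond breaks) and ring A by 5-exo attack of oxygen on the allyl terminus C8, which forms the O–C8 bond. C8 is the only new stereocentre: the two-atom tether on C7 reaches C8 only from its own face, so the lactone is cis-fused and C8 follows from C7. The step needs regioselection between the termini C8 and C10 and suppression of proton loss or 1,2-shift at the tertiary C10: a five-membered ring is possible only at C8, the non-nucleophilic counter-ion and hindered base leave no other nucleophile or acid, and the inductively withdrawing ketal at C1 shifts positive charge from C10 toward C8.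

Step 5
Reactants: 7 cis-fused bromo lactone ketal (rings A and B)
Product: 8 saturated lactone ketal (C10 methyl cis to the lactone oxygen)
Conditions: H2 (1 atm), Pd/C, Et3N, EtOAc, rt
Reagents that add atoms: none
Why: Heterogeneous hydrogenation with hydrogenolysis of the vinyl C–Br bond; H2 should add to C9=C10 on the convex face of the cis-fused bicycle, anti to the allylic lactone oxygen on C8, placing the C10 methyl cis to the lactone.

Step 6
Reactants: 8 saturated lactone ketal (C10 methyl cis to the lactone oxygen)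
Product: 9 (3aR,7S,8aR)-7-methylhexahydro-2H-cyclohepta[b]furan-2,6(3H)-dione
Conditions: PPTS, acetone/H2O, 50 °C
Reagents that add atoms: water, O
Why: Acid-catalysed ketal hydrolysis; the mild acid should leave the lactone and the α-stereocentre C10 untouched.

Step 7
Reactants: 9 (3aR,7S,8aR)-7-methylhexahydro-2H-cyclohepta[b]furan-2,6(3H)-dione
Product: 11 ring B enone (C1 ketone conjugated to C5=C6), via silyl enol ether 10 (not isolated)
Conditions: LiN(iPr)2, Me3SiCl, THF, −78 °C; then Pd(OAc)2 (10 mol %), O2 (1 atm), DMSO, rt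
Reagents that add atoms: none
Why: Kinetic deprotonation of the ketone at the less substituted α-carbon C5 (ketone more acidic than lactone), then Saegusa oxidation (β-hydride elimination of the palladium enolate toward C6), should give the C5=C6 enone without touching C10.

Step 8
Reactants: 11 ring B enone (C1 ketone conjugated to C5=C6)
Product: 12 C5-hydroxymethyl enone
Conditions: 37% aq. CH2O, nBu3P (20 mol %), THF, rt
Reagents that add atoms: formaldehyde, C=O
Why: Morita–Baylis–Hillman reaction: the phosphine adds to C6 and the resulting enolate is hydroxymethylated at C5; no stereocentre is formed.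

Step 9
Reactants: 12 C5-hydroxymethyl enone
Product: 13 tert-butyl carbonate of 12
Conditions: Boc2O, DMAP (5 mol %), CH2Cl2, 0 °C
Reagents that add atoms: di-tert-butyl dicarbonate, CC(C)(C)OC(=O)OC(=O)OC(C)(C)C
Why: O-Acylation of the primary allylic alcohol installs the leaving group for the allylic alkylation of step 19.

Step 10
Reactants: 1 tert-butyl 4-oxobutanoate; 2 pent-1-en-3-one
Product: 15 tert-butyl 2-[(1S)-3-methyl-4-oxocyclohex-2-en-1-yl]acetate, via keto aldehyde 14 (not isolated)
Conditions: (S)-2-[methoxy(diphenyl)methyl]pyrrolidine (5 mol %), ethyl 3,4-dihydroxybenzoate (20 mol %), neat, 4 °C; then LiOH (0.2 equiv), iPrOH, rt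
Reagents that add atoms: none
Why: Same enamine Michael/aldol condensation as step 1 with the antipodal catalyst, which should set C7' as S.

Step 11
Reactants: 15 tert-butyl 2-[(1S)-3-methyl-4-oxocyclohex-2-en-1-yl]acetate
Product: 16 tert-butyl 2-[(8S)-6-methyl-1,4-dioxaspiro[4.5]dec-6-en-8-yl]acetate
Conditions: Me3SiOCH2CH2OSiMe3, Me3SiOTf (2 mol %), CH2Cl2, −78 °C
Reagents that add atoms: 1,2-bis(trimethylsilyloxy)ethane, C[Si](C)(C)OCCO[Si](C)(C)C
Why: Ketalization as in step 2, mirror-image series.

Step 12
Reactants: 16 tert-butyl 2-[(8S)-6-methyl-1,4-dioxaspiro[4.5]dec-6-en-8-yl]acetate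
Product: 17 enantiomer of dibromocyclopropane 6
Conditions: CHBr3, KOtBu, pentane, 0 °C
Reagents that add atoms: bromoform, BrC(Br)Br
Why: Dibromocarbene addition as in step 3.

Step 13
Reactants: 17 enantiomer of dibromocyclopropane 6
Product: 18 enantiomer of bromo lactone ketal 7 (rings D and E)
Conditions: AgBF4 (1.5 equiv), 2,6-di-tert-butyl-4-methylpyridine, CH2Cl2, 0 °C to rt
Reagents that add atoms: none
Why: Same electrocyclic ring expansion/lactonization as step 4; it should form ring E and the cis-fused lactone of ring D with C8' fixed by C7'.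

Step 14
Reactants: 18 enantiomer of bromo lactone ketal 7 (rings D and E)
Product: 19 enantiomer of saturated lactone ketal 8
Conditions: H2 (1 atm), Pd/C, Et3N, EtOAc, rt
Reagents that add atoms: none
Why: Convex-face hydrogenation/hydrodebromination as in step 5 should set C10'.

Step 15
Reactants: 19 enantiomer of saturated lactone ketal 8
Product: 20 (3aS,7R,8aS)-7-methylhexahydro-2H-cyclohepta[b]furan-2,6(3H)-dione
Conditions: PPTS, acetone/H2O, 50 °C
Reagents that add atoms: water, O
Why: Ketal hydrolysis as in step 6.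

Step 16
Reactants: 20 (3aS,7R,8aS)-7-methylhexahydro-2H-cyclohepta[b]furan-2,6(3H)-dione
Product: 21 (3aS,7R,8aS)-7-methyl-2-oxo-3,3a,4,7,8,8a-hexahydro-2H-cyclohepta[b]furan-6-yl trifluoromethanesulfonate
Conditions: KN(SiMe3)2 (1.05 equiv), PhNTf2, THF, −78 °C
Reagents that add atoms: N-phenylbis(trifluoromethanesulfonimide), O=S(=O)(N(c1ccccc1)S(=O)(=O)C(F)(F)F)C(F)(F)F
Why: Kinetic enolization at the α-methylene C5' instead of the α-methine C10' (ketone more acidic than lactone) and O-triflation should give the less substituted enol triflate.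

Step 17
Reactants: 21 (3aS,7R,8aS)-7-methyl-2-oxo-3,3a,4,7,8,8a-hexahydro-2H-cyclohepta[b]furan-6-yl trifluoromethanesulfonate
Product: 22 (3aS,7R,8aS)-7-methyl-6-[2-(2-methyl-1,3-dioxolan-2-yl)ethyl]-3,3a,4,7,8,8a-hexahydro-2H-cyclohepta[b]furan-2-one
Conditions: 9-BBN-H, 2-methyl-2-vinyl-1,3-dioxolane, THF, rt; then 21, Pd(dppf)Cl2 (5 mol %), K3PO4, DMF/H2O, 50 °C
Reagents that add atoms: 2-methyl-2-vinyl-1,3-dioxolane, C=CC1(C)OCCO1
Why: B-alkyl Suzuki–Miyaura coupling of the enol triflate with the alkylborane from anti-Markovnikov hydroboration should install the protected 3-oxobutyl chain on C1' and fix the C1'=C5' double bond.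

Step 18
Reactants: 22 (3aS,7R,8aS)-7-methyl-6-[2-(2-methyl-1,3-dioxolan-2-yl)ethyl]-3,3a,4,7,8,8a-hexahydro-2H-cyclohepta[b]furan-2-one
Product: 23 C11'-acetyl lactone (β-keto lactone)
Conditions: LiN(iPr)2 (2.2 equiv), THF, −78 °C; MeC(O)N(OMe)Me; AcOH quench
Reagents that add atoms: N-methoxy-N-methylacetamide, CC(=O)N(C)OC
Why: Claisen-type C-acylation of the lactone enolate with the N-methoxy-N-methyl amide (two equivalents of base because the product is deprotonated); the new centre C11' is epimerizable and is redefined in step 19.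

Step 19
Reactants: 13 tert-butyl carbonate of 12; 23 C11'-acetyl lactone (β-keto lactone)
Product: 24 coupled enone (C13' bonded to C5 and to quaternary C11')
Conditions: DABCO (20 mol %), THF, rt
Reagents that add atoms: none
Why: Amine-catalysed allylic alkylation of the Morita–Baylis–Hillman carbonate (two successive SN2' events; the expelled tert-butyl carbonate loses CO2 and deprotonates 23): the planar β-keto lactone enolate should take up C13' on its convex face, anti to C6', leaving the acetyl carbon C3 syn to C6' at the quaternary C11'.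

Step 20
Reactants: 24 coupled enone (C13' bonded to C5 and to quaternary C11')
Product: 25 ring C ketol (C1–OH cis to the C10 methyl; C5=C6 retained)
Conditions: LiN(iPr)2 (1.05 equiv), THF, −78 °C; AcOH quench at −78 °C
Reagents that add atoms: none
Why: Kinetic deprotonation of the acetyl methyl (the only unhindered α-CH3) and intramolecular aldol addition (6-exo) of the lithium enolate to the C1 carbonyl close ring C; C2 should attack C1 on the convex face, anti to the C10 methyl and the ring A lactone, so the C1 oxygen ends cis to that methyl, and because C3 and C5 are sp2 the spiro centre C11' exerts little bias.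

Step 21
Reactants: 25 ring C ketol (C1–OH cis to the C10 methyl; C5=C6 retained)
Product: 26 cis-fused ketol (H5 cis to C1–OH)
Conditions: H2 (50 atm), [Rh(nbd)(dppb)]BF4 (5 mol %), CH2Cl2, rt
Reagents that add atoms: none
Why: Hydroxyl-directed homogeneous hydrogenation: the cationic rhodium diphosphine complex binds the tertiary C1–OH and should deliver H2 to the allylic C5=C6 bond on the OH face, giving the cis B/C fusion; the unfunctionalized trisubstituted C1'=C5' alkene is inert to this catalyst.

Step 22
Reactants: 26 cis-fused ketol (H5 cis to C1–OH)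
Product: 27 C1 trimethylsilyl ether of 26
Conditions: Me3SiOTf, 2,6-lutidine, CH2Cl2, −78 °C
Reagents that add atoms: trimethylsilyl trifluoromethanesulfonate, C[Si](C)(C)OS(=O)(=O)C(F)(F)F
Why: Silylation of the tertiary aldol hydroxyl should prevent retro-aldol cleavage when C3 is enolized.

Step 23
Reactants: 27 C1 trimethylsilyl ether of 26
Product: 28 C2=C3 enol triflate
Conditions: KN(SiMe3)2, PhNTf2, THF, −78 °C
Reagents that add atoms: N-phenylbis(trifluoromethanesulfonimide), O=S(=O)(N(c1ccccc1)S(=O)(=O)C(F)(F)F)C(F)(F)F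
Why: The C3 ketone can enolize only toward C2 (C11' is quaternary), and O-triflation of the potassium enolate at low temperature should outrun β-elimination of the silyloxy group.

Step 24
Reactants: 28 C2=C3 enol triflate
Product: 31 ring A α-methylene lactone enol triflate, via Mannich amine 29 (not isolated), via ammonium iodide 30 (not isolated)
Conditions: LiN(iPr)2, THF, −78 °C; CH2=NMe2 I; then MeI, THF, rt; then aq. NaHCO3, CH2Cl2
Reagents that add atoms: N,N-dimethylmethyleneiminium iodide (Eschenmoser's salt), C=[N+](C)C.[I-]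
Why: α-Methylenation of lactone A: its enolate (the only acidic C–H left; lactone D has no α-hydrogen) undergoes a Mannich reaction with Eschenmoser's salt and the quaternized amine eliminates to the exocyclic methylene.

Step 25
Reactants: 31 ring A α-methylene lactone enol triflate
Product: 33 target CNP0195550.4, via enol ether 32 (not isolated)
Conditions: Bu3Sn(C(OEt)=CH2), Pd(PPh3)4 (5 mol %), LiCl, THF, 65 °C; then 1 M HCl, THF, rt
Reagents that add atoms: tributyl(1-ethoxyvinyl)stannane, CCCC[Sn](CCCC)(CCCC)C(=C)OCC; water, O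
Why: Stille coupling of the enol triflate with the 1-ethoxyvinyl stannane (acetyl anion equivalent), then mild acid hydrolysis, should unmask the C3 acetyl and cleave the tertiary silyl ether and the side-chain ketal in the same operation; no stereocentre is touched.

**Compound list**

1 | tert-butyl 4-oxobutanoate | O=CCCC(=O)OC(C)(C)C | starting material
2 | pent-1-en-3-one (ethyl vinyl ketone) | C=CC(=O)CC | starting material
3 | tert-butyl (3R)-3-formyl-6-oxooctanoate | O=C[C@@H](CC(=O)OC(C)(C)C)CCC(=O)CC | intermediate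
4 | tert-butyl 2-[(1R)-3-methyl-4-oxocyclohex-2-en-1-yl]acetate | CC1=C[C@@H](CC(=O)OC(C)(C)C)CCC1=O | intermediate
5 | tert-butyl 2-[(8R)-6-methyl-1,4-dioxaspiro[4.5]dec-6-en-8-yl]acetate | CC1=C[C@@H](CC(=O)OC(C)(C)C)CCC12OCCO2 | intermediate
6 | tert-butyl 2-[7',7'-dibromo-1'-methylspiro[1,3-dioxolane-2,2'-bicyclo[4.1.0]heptan]-5'-yl]acetate (cyclopropane trans to the acetate arm; C5' configured as C8 of 5) | C[C@@]12C(Br)(Br)[C@@H]1[C@@H](CC(=O)OC(C)(C)C)CCC23OCCO3 | intermediate
7 | cis-fused bromo lactone ketal: γ-lactone (O on C8, C11 on C7, H7 and H8 cis) on a cycloheptene with C9(Br)=C10(CH3) and the C1 ethylene ketal | O=C1O[C@@H]2C(Br)=C(C)C3(OCCO3)CC[C@@H]2C1 | intermediate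
8 | saturated lactone ketal: 7 with C9H2 and C10H(CH3), methyl cis to the lactone oxygen | O=C1O[C@@H]2C[C@H](C)C3(OCCO3)CC[C@@H]2C1 | intermediate
9 | (3aR,7S,8aR)-7-methylhexahydro-2H-cyclohepta[b]furan-2,6(3H)-dione (xanthanolide 7R,8R,10S; C1 ketone) | O=C1O[C@@H]2C[C@H](C)C(=O)CC[C@@H]2C1 | intermediate
10 | kinetic trimethylsilyl enol ether of 9 (C1–OSiMe3, C1=C5) | O=C1O[C@@H]2C[C@H](C)C(O[Si](C)(C)C)=CC[C@@H]2C1 | intermediate
11 | ring B enone: 9 with a C5=C6 double bond conjugated to the C1 ketone | O=C1O[C@@H]2C[C@H](C)C(=O)C=C[C@@H]2C1 | intermediate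
12 | C5-hydroxymethyl derivative of 11 | O=C1O[C@@H]2C[C@H](C)C(=O)C(CO)=C[C@@H]2C1 | intermediate
13 | tert-butyl carbonate of 12 | O=C1O[C@@H]2C[C@H](C)C(=O)C(COC(=O)OC(C)(C)C)=C[C@@H]2C1 | intermediate
14 | tert-butyl (3S)-3-formyl-6-oxooctanoate | O=C[C@H](CC(=O)OC(C)(C)C)CCC(=O)CC | intermediate
15 | tert-butyl 2-[(1S)-3-methyl-4-oxocyclohex-2-en-1-yl]acetate | CC1=C[C@H](CC(=O)OC(C)(C)C)CCC1=O | intermediate
16 | tert-butyl 2-[(8S)-6-methyl-1,4-dioxaspiro[4.5]dec-6-en-8-yl]acetate | CC1=C[C@H](CC(=O)OC(C)(C)C)CCC12OCCO2 | intermediate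
17 | enantiomer of 6 | C[C@]12C(Br)(Br)[C@H]1[C@H](CC(=O)OC(C)(C)C)CCC23OCCO3 | intermediate
18 | enantiomer of 7 | O=C1O[C@H]2C(Br)=C(C)C3(OCCO3)CC[C@H]2C1 | intermediate
19 | enantiomer of 8 | O=C1O[C@H]2C[C@@H](C)C3(OCCO3)CC[C@H]2C1 | intermediate
20 | (3aS,7R,8aS)-7-methylhexahydro-2H-cyclohepta[b]furan-2,6(3H)-dione (enantiomer of 9) | O=C1O[C@H]2C[C@@H](C)C(=O)CC[C@H]2C1 | intermediate
21 | (3aS,7R,8aS)-7-methyl-2-oxo-3,3a,4,7,8,8a-hexahydro-2H-cyclohepta[b]furan-6-yl trifluoromethanesulfonate | O=C1O[C@H]2C[C@@H](C)C(OS(=O)(=O)C(F)(F)F)=CC[C@H]2C1 | intermediate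
22 | (3aS,7R,8aS)-7-methyl-6-[2-(2-methyl-1,3-dioxolan-2-yl)ethyl]-3,3a,4,7,8,8a-hexahydro-2H-cyclohepta[b]furan-2-one | O=C1O[C@H]2C[C@@H](C)C(CCC3(C)OCCO3)=CC[C@H]2C1 | intermediate
23 | C11'-acetyl derivative of 22 (acetyl trans to C6'; epimerizable β-keto lactone) | CC(=O)[C@@H]1C(=O)O[C@H]2C[C@@H](C)C(CCC3(C)OCCO3)=CC[C@@H]12 | intermediate
24 | coupled enone: enone 11 carrying on C5 the methylene C13' that is bonded to the quaternary C11' of the acetyl lactone (C13' anti to C6') | CC(=O)[C@@]1(CC2=C[C@@H]5CC(=O)O[C@@H]5C[C@H](C)C2=O)C(=O)O[C@H]3C[C@@H](C)C(CCC4(C)OCCO4)=CC[C@@H]13 | intermediate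
25 | ring C ketol: C2–C1 bond closed, tertiary C1–OH cis to the C10 methyl, C3 ketone, C5=C6 retained | C1C(=O)O[C@@H]2C[C@H](C)[C@@]3(O)CC(=O)[C@@]4(CC3=C[C@H]12)C(=O)O[C@H]1C[C@@H](C)C(CCC5(C)OCCO5)=CC[C@H]14 | intermediate
26 | cis-fused ketol: 5,6-dihydro-25 with H5 cis to the C1–OH | C1C(=O)O[C@@H]2C[C@H](C)[C@@]3(O)CC(=O)[C@@]4(C[C@H]3C[C@H]12)C(=O)O[C@H]1C[C@@H](C)C(CCC5(C)OCCO5)=CC[C@H]14 | intermediate
27 | C1 trimethylsilyl ether of 26 | C1C(=O)O[C@@H]2C[C@H](C)[C@@]3(O[Si](C)(C)C)CC(=O)[C@@]4(C[C@H]3C[C@H]12)C(=O)O[C@H]1C[C@@H](C)C(CCC5(C)OCCO5)=CC[C@H]14 | intermediate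
28 | C2=C3 enol triflate of 27 | C1C(=O)O[C@@H]2C[C@H](C)[C@@]3(O[Si](C)(C)C)C=C(OS(=O)(=O)C(F)(F)F)[C@@]4(C[C@H]3C[C@H]12)C(=O)O[C@H]1C[C@@H](C)C(CCC5(C)OCCO5)=CC[C@H]14 | intermediate
29 | C11-(dimethylaminomethyl) derivative of 28 (aminomethyl on the convex face) | CN(C)C[C@H]1C(=O)O[C@@H]2C[C@H](C)[C@@]3(O[Si](C)(C)C)C=C(OS(=O)(=O)C(F)(F)F)[C@@]4(C[C@H]3C[C@H]12)C(=O)O[C@H]1C[C@@H](C)C(CCC5(C)OCCO5)=CC[C@H]14 | intermediate
30 | trimethylammonium iodide of 29 | C[N+](C)(C)C[C@H]1C(=O)O[C@@H]2C[C@H](C)[C@@]3(O[Si](C)(C)C)C=C(OS(=O)(=O)C(F)(F)F)[C@@]4(C[C@H]3C[C@H]12)C(=O)O[C@H]1C[C@@H](C)C(CCC5(C)OCCO5)=CC[C@H]14.[I-] | intermediate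
31 | ring A α-methylene lactone: 28 with the exocyclic C11=C13 methylene | C=C1C(=O)O[C@@H]2C[C@H](C)[C@@]3(O[Si](C)(C)C)C=C(OS(=O)(=O)C(F)(F)F)[C@@]4(C[C@H]3C[C@H]12)C(=O)O[C@H]1C[C@@H](C)C(CCC5(C)OCCO5)=CC[C@H]14 | intermediate
32 | 1-ethoxyvinyl compound: 31 with C(OEt)=CH2 on C3 in place of the triflate | C=C1C(=O)O[C@@H]2C[C@H](C)[C@@]3(O[Si](C)(C)C)C=C(C(=C)OCC)[C@@]4(C[C@H]3C[C@H]12)C(=O)O[C@H]1C[C@@H](C)C(CCC5(C)OCCO5)=CC[C@H]14 | intermediate
33 | CNP0195550.4 | C=C1C(=O)O[C@@H]2C[C@H](C)[C@@]3(O)C=C(C(C)=O)[C@@]4(C[C@H]3C[C@H]12)C(=O)O[C@H]1C[C@@H](C)C(CCC(C)=O)=CC[C@H]14 | target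

**Step count and risks**

Total step count: 25. Longest linear sequence: 16 steps (steps 1–9, then 19–25; the branch 10–18 is equally long).

Steps most likely to fail:

1. Step 4 (and its mirror, step 13). The allyl cation may lose a proton, or undergo a 1,2-alkyl shift toward the ketal carbon, faster than the ester oxygen closes the ring. Fallback: from 6, solvolysis with AgOAc in AcOH lets the solvent trap the cation at once and should give the allylic acetate F1 (acetate on C8, trans to the arm). Methanolysis (K2CO3, MeOH) should give the alcohol F2 and MsCl/Et3N the mesylate F3. On warming in toluene, F3 should be displaced from the rear by the tert-butyl ester carbonyl (intramolecular SN2 with inversion, loss of 2-methylpropene), which returns to 7 with the cis lactone. The mirror-image sequence would serve 17 to 18.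

2. Step 20. The enolate may add 1,4 to C6 instead of 1,2 to C1, the enone may be deprotonated at C7 with opening of lactone A, or the facial selectivity at C1 may be poor. Fallback: from 24, in-situ trapping (LiN(iPr)2/Me3SiCl, −78 °C) should give the silyl enol ether F6 and N-bromosuccinimide the bromo ketone F7. SmI2 in THF at −78 °C should then generate a trivalent samarium enolate that adds 1,2 to the C1 carbonyl under chelation (Reformatsky-type closure), coming back to the route at 25.

3. Step 5 (and its mirror, step 14). The allylic C8–O bond may be hydrogenolysed, or hydrogen may add to the wrong face at C10. Fallback: from 7, radical debromination (Bu3SnH, AIBN, toluene, 80 °C) should give the alkene F4 and ketal hydrolysis (PPTS, aqueous acetone) the enone F5. Conjugate reduction with [(Ph3P)CuH]6, followed by kinetic protonation of the enolate at C10 on the convex face, should rejoin the route at 9. The same sequence would take 18 to 20.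

Further compounds
F1 | step 4 | tert-butyl ester with allylic acetate on C8 trans to the acetate arm (ring-expanded bromo cycloheptene ketal) | CC(=O)O[C@H]1C(Br)=C(C)C2(OCCO2)CC[C@@H]1CC(=O)OC(C)(C)C
F2 | step 4 | allylic alcohol from F1 (C8–OH trans to the acetate arm) | O[C@H]1C(Br)=C(C)C2(OCCO2)CC[C@@H]1CC(=O)OC(C)(C)C
F3 | step 4 | methanesulfonate of F2 | CS(=O)(=O)O[C@H]1C(Br)=C(C)C2(OCCO2)CC[C@@H]1CC(=O)OC(C)(C)C
F4 | step 5 | debrominated lactone ketal with C9=C10 double bond | O=C1O[C@@H]2C=C(C)C3(OCCO3)CC[C@@H]2C1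
F5 | step 5 | enone lactone (C1 ketone conjugated to C9=C10) | O=C1O[C@@H]2C=C(C)C(=O)CC[C@@H]2C1
F6 | step 20 | trimethylsilyl enol ether of the acetyl group of 24 | C=C(O[Si](C)(C)C)[C@@]1(CC2=C[C@@H]5CC(=O)O[C@@H]5C[C@H](C)C2=O)C(=O)O[C@H]3C[C@@H](C)C(CCC4(C)OCCO4)=CC[C@@H]13
F7 | step 20 | bromoacetyl analogue of 24 | BrCC(=O)[C@@]1(CC2=C[C@@H]5CC(=O)O[C@@H]5C[C@H](C)C2=O)C(=O)O[C@H]3C[C@@H](C)C(CCC4(C)OCCO4)=CC[C@@H]13
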